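All runs were computed for substances that don't exist; the scatter is artificial.

Saturday's flask has stopped rising.

all flasks: substrate 23 mM

|  | catalyst | remark | time |
|---|---|---|---|
| Saturday's | 0.42 mol% | the very flask that is asked about, followed so far |  |
| Tuesday's | 0.63 mol% | run made earlier |  |
| flask | 0.42 mol% |  | 4.0 h |

- Saturday's (time / h: target / %): 0.333: 29.9; 0.500: 32.1; 0.833: 33.6; 1.33: 34.4; 2.50: 33.3; 4.00: 33.8
- Tuesday's (time / min: target / %): 6.00: 17.6; 15.0: 26.4; 30.0: 33.5; 50.0: 33.8; 60.0: 32.9; 80.0: 34.9

(readings scatter by 1 percentage point)

- red: at 4.0 h add substrate, 50.0 % of the amount charged, then wait 8.0 h
- violet: at 4.0 h add catalyst, 50.0 % of the amount charged, then wait 8.0 h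
- blue: change nothing and wait 8.0 h more
- ochre: at 4.0 h take out 90 % of the target then present, then wait 8.0 h

- target taken out counts as made
- the numbers in the tables scatter by 1 percentage point (one standard deviation)
- additions bring no volume worth counting

- target, in percent of the substrate first charged, at 4.0 h
- what to do for the largest gain in target; "none" if nothing gains more than 2 percentage points (red / violet / blue / ochre / none)
- target present, with what was taken out counted in, in percent of the substrate first charged, after red
- target present, with what was taken out counted in, in percent of the substrate first charged, after ochre

For the next person at the bench: the target in Saturday's flask has stayed level since about 0.833 h. Tuesday's run, with 0.63 mol% of catalyst against 0.42 mol%, levels off at the same height. Once forward and back rates balance, dividing one by the other removes time from the reckoning. The late readings of both runs average 33.8 %; this reading is the rest share, the part of the material in the flask that stands as target at balance. Do not expect gain from waiting or from more catalyst, since neither run rises further and the two loadings level off alike.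

After red: rest share × (charge + addition) = 50.8 %

After ochre: taken out 30.5 %, plus rest share × what remains = 54.0 %

The wait of 8.0 h is longer than the 1.33 h by which Saturday's readings had levelled, and ochre's 54.0 % stands above red's 50.8 %, so ochre is the choice of this reckoning.

The forecast says “this looks like an equilibrium” and gives 33.8 %, 50.7 % after red and 53.9 % after ochre, choosing ochre.

The simulation gives 33.7 %, 50.5 % after red and 53.7 % after ochre, so ochre gains 20 percentage points, red 17 points and violet 0 points.

    substrate ⇌ target (K = 14.0, k = 9.10 × 10⁻⁴ s⁻¹)
    target ⇌ isomer of the product (K = 1.90, k = 0.00120 s⁻¹)
    isomer of the product + catalyst ⇌ substrate + catalyst, rate k3*[catalyst]*[isomer of the product] forward; the back reaction follows from the equilibrium constant (k = 9.70 M⁻¹ s⁻¹)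

Beside the target at 4.00 h, Saturday's flask holds 63.9 % isomer of the product and 2.40 % substrate, a composition the rest share does not show. The neighbouring flask has 9.2 mM of substrate at the same loading. There the rest share gives 3.11 mM of target, and that flask holds 33.7 % of its charge as target at 4.00 h, which is 3.10 mM.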